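**Plan**

- Labels: benzofuran positions O1, C2, C3, C3a to C7a; C9 is the CH2OH carbon on C3; ring A is the benzo ring, ring B the dihydrofuran, ring C the syringyl ring.
- Retrosynthesis: the C5–vinyl bond is cut first (Heck) and C9 is taken back to a methyl ester. Ring B is then re-expanded: since C9 sits on C3 next to C3a, ring B with C9 is the ring-contracted isomer of a 2-arylchroman-4-one whose ketone carbon is C9, bonded to C3a. This cuts C3–C3a and restores C9–C3a. Last, the C2–ring C bond of that flavanone is cut to a chromone and an arylboronic acid.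
- Forward: the pyranone is closed on the brominated acetophenone, ring C is added at C2, the pyranone is contracted to ring B by a 1,2-shift of ring A, the C9 ester is reduced, and the acrylate chain is joined at C5.
- Stereochemistry: C2 (S) comes from the enantioselective palladium-catalysed conjugate addition and is not touched afterwards. C3 is set trans to the C2 aryl group in the ring contraction (3S as the ester, 3R after reduction, a change of descriptor only).

Key step: step 7

Assumption: the facial sense of the palladium pyridine-oxazoline catalyst on chromones is taken to follow that of β-substituted cyclic enones, so the (R)-ligand is expected to give the (S)-flavanone; if the sense proves opposite, the (S)-ligand is used in the same way.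

**Route**

Step 1
Reactants: 1 1-(2-hydroxy-3-methoxyphenyl)ethan-1-one (2'-hydroxy-3'-methoxyacetophenone)
Product: 2 1-(5-bromo-2-hydroxy-3-methoxyphenyl)ethan-1-one
Conditions: NBS (1.05 equiv), MeCN, 0 °C to rt
Reagents that add atoms: N-bromosuccinimide, O=C1CCC(=O)N1Br
Why: Electrophilic aromatic bromination in which the free hydroxyl directs para to C5', a position that is also meta to the acetyl group, so a single ring position should react while the methyl ketone is left alone.

Step 2
Reactants: 2 1-(5-bromo-2-hydroxy-3-methoxyphenyl)ethan-1-one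
Product: 4 6-bromo-8-methoxy-4H-chromen-4-one, via enaminone 3 (not isolated)
Conditions: Me2NCH(OMe)2, toluene, 110 °C; then conc. HCl, CH2Cl2, 40 °C
Reagents that add atoms: N,N-dimethylformamide dimethyl acetal, COC(OC)N(C)C
Why: Condensation of the methyl ketone with the amide acetal gives the vinylogous amide, and acid then drives conjugate addition of the phenol with loss of dimethylamine (enaminone route to chromones).

Step 3
Reactants: 5 4-bromo-2,6-dimethoxyphenol
Product: 6 4-bromo-2,6-dimethoxyphenyl pivalate
Conditions: t-BuCOCl, Et3N, DMAP (cat.), CH2Cl2, 0 °C to rt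
Reagents that add atoms: pivaloyl chloride, CC(C)(C)C(=O)Cl
Why: DMAP-catalysed O-acylation of the phenol gives a hindered ester that should survive the borylation and the acidic oxidation of step 7 and that lowers the electron density of ring C.

Step 4
Reactants: 6 4-bromo-2,6-dimethoxyphenyl pivalate
Product: 7 2,6-dimethoxy-4-(4,4,5,5-tetramethyl-1,3,2-dioxaborolan-2-yl)phenyl pivalate
Conditions: B2pin2, PdCl2(dppf) (3 mol %), KOAc, 1,4-dioxane, 85 °C
Reagents that add atoms: bis(pinacolato)diboron, CC1(C)OB(OC1(C)C)B1OC(C)(C)C(C)(C)O1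
Why: Miyaura borylation of the aryl bromide, in which the aryl pivalate C–O bond is inert to zerovalent palladium and the weak acetate base leaves the ester intact.

Step 5
Reactants: 7 2,6-dimethoxy-4-(4,4,5,5-tetramethyl-1,3,2-dioxaborolan-2-yl)phenyl pivalate
Product: 8 [3,5-dimethoxy-4-(pivaloyloxy)phenyl]boronic acid
Conditions: NaIO4, NH4OAc, acetone/H2O, rt
Reagents that add atoms: water, O
Why: Oxidative deprotection of a pinacol boronate, in which periodate cleaves the pinacol released by hydrolysis so that the equilibrium is pulled to the free boronic acid under near-neutral conditions that spare the pivalate.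

Step 6
Reactants: 4 6-bromo-8-methoxy-4H-chromen-4-one; 8 [3,5-dimethoxy-4-(pivaloyloxy)phenyl]boronic acid
Product: 9 4-[(2S)-6-bromo-8-methoxy-4-oxochroman-2-yl]-2,6-dimethoxyphenyl pivalate
Conditions: Pd(OCOCF3)2 (5 mol %), (R)-4-tert-butyl-2-(pyridin-2-yl)-4,5-dihydrooxazole (6 mol %), NH4PF6 (30 mol %), H2O (5 equiv), ClCH2CH2Cl, 60 °C
Reagents that add atoms: none
Why: Palladium-catalysed enantioselective conjugate addition of an arylboronic acid to a chromone, in which the aryl group passes from boron to the cationic divalent palladium complex, adds across C2=C3 on the face left open by the tert-butyl group of the ligand to set C2 as S, and the palladium enolate is protonated by water, the C6–Br bond staying intact because no zerovalent palladium takes part.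

Step 7
Reactants: 9 4-[(2S)-6-bromo-8-methoxy-4-oxochroman-2-yl]-2,6-dimethoxyphenyl pivalate
Product: 12 methyl (2S,3S)-5-bromo-2-[3,5-dimethoxy-4-(pivaloyloxy)phenyl]-7-methoxy-2,3-dihydro-1-benzofuran-3-carboxylate (2,3-trans), via methyl enol ether 10 (not isolated), via C3 iodane 11 (not isolated)
Conditions: PhI(OAc)2 (1.2 equiv), conc. H2SO4, HC(OMe)3, rt; then aq. NaHCO3
Reagents that add atoms: trimethyl orthoformate, COC(OC)OC; water, O
Why: Acid and trimethyl orthoformate convert the ketone into methyl enol ether 10, which attacks the trivalent iodine of PhI(OAc)2 through C3 on the face opposite the C2 aryl group to give iodane 11, whose equatorial C3–I bond lies antiperiplanar to the C4–C4a ring bond. Ring A then shifts from C4 to C3 as iodobenzene departs, forming the C3–C3a bond, and the dimethoxycarbenium ion left at the former C4 becomes the methyl ester on aqueous work-up. The closest known reaction type is the oxidative ring contraction of flavanones to methyl 2-aryl-2,3-dihydrobenzofuran-3-carboxylates by trivalent iodine in trimethyl orthoformate, a 1,2-aryl shift of the semipinacol kind. Ring B is closed by contraction of the six-membered pyranone in this shift and not by a cyclisation, and since the O1–C2 bond is never broken the S centre at C2 is carried over unchanged. The new C3 centre should be trans to the C2 aryl group, both because anti migration from the trans iodane leads there directly and because the ester α-carbon can equilibrate to the less hindered trans isomer. The step needs ring A to migrate in preference to the C2 aryl group (isoflavone path) and to simple dehydrogenation (flavone path), which the substrate secures by the pivaloyl group that makes ring C a poor migrating group and by O1 standing ortho to the migrating carbon of ring A.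

Step 8
Reactants: 12 methyl (2S,3S)-5-bromo-2-[3,5-dimethoxy-4-(pivaloyloxy)phenyl]-7-methoxy-2,3-dihydro-1-benzofuran-3-carboxylate
Product: 13 4-[(2S,3R)-5-bromo-3-(hydroxymethyl)-7-methoxy-2,3-dihydro-1-benzofuran-2-yl]-2,6-dimethoxyphenol
Conditions: LiAlH4 (3 equiv), THF, 0 °C; then EtOAc, aq. KNaC4H4O6 (potassium sodium tartrate)
Reagents that add atoms: none
Why: Hydride reduction of the methyl ester to the C9 alcohol with concurrent reductive cleavage of the aryl pivalate, which at 0 °C should outrun deprotonation at C3 (and with it opening of ring B by loss of the O1 phenoxide) and should leave the aryl bromide and both stereocentres untouched.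

Step 9
Reactants: 13 4-[(2S,3R)-5-bromo-3-(hydroxymethyl)-7-methoxy-2,3-dihydro-1-benzofuran-2-yl]-2,6-dimethoxyphenol; 14 methyl acrylate
Product: 15 methyl (E)-3-[(2S,3R)-2-(4-hydroxy-3,5-dimethoxyphenyl)-3-(hydroxymethyl)-7-methoxy-2,3-dihydro-1-benzofuran-5-yl]prop-2-enoate
Conditions: Pd(OAc)2 (5 mol %), P(o-tol)3 (12 mol %), Et3N, DMF, 100 °C, argon
Reagents that add atoms: none
Why: Mizoroki–Heck reaction in which zerovalent palladium inserts into the C5–Br bond, the acrylate undergoes syn insertion and syn β-hydride elimination gives the E cinnamate, a coupling that tolerates free hydroxyl groups.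

Step 10
Reactants: 15 methyl (E)-3-[(2S,3R)-2-(4-hydroxy-3,5-dimethoxyphenyl)-3-(hydroxymethyl)-7-methoxy-2,3-dihydro-1-benzofuran-5-yl]prop-2-enoate
Product: 16 (E)-3-[(2S,3R)-2-(4-hydroxy-3,5-dimethoxyphenyl)-3-(hydroxymethyl)-7-methoxy-2,3-dihydro-1-benzofuran-5-yl]prop-2-enoic acid
Conditions: LiOH, THF/MeOH/H2O, rt, argon; then 1 M HCl to pH 3
Reagents that add atoms: lithium hydroxide, [Li+].[OH-]
Why: Saponification of the methyl cinnamate under mild conditions, in which no C3 ester remains to trigger base-induced opening of ring B, so that acidification should give the acid with C2, C3 and the E alkene unchanged.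

**Compound list**

1 | 1-(2-hydroxy-3-methoxyphenyl)ethan-1-one | CC(=O)c1cccc(OC)c1O | starting material
2 | 1-(5-bromo-2-hydroxy-3-methoxyphenyl)ethan-1-one | CC(=O)c1cc(Br)cc(OC)c1O | intermediate
3 | (E)-1-(5-bromo-2-hydroxy-3-methoxyphenyl)-3-(dimethylamino)prop-2-en-1-one | CN(C)/C=C/C(=O)c1cc(Br)cc(OC)c1O | intermediate
4 | 6-bromo-8-methoxy-4H-chromen-4-one | COc1cc(Br)cc2c(=O)ccoc12 | intermediate
5 | 4-bromo-2,6-dimethoxyphenol | COc1cc(Br)cc(OC)c1O | starting material
6 | 4-bromo-2,6-dimethoxyphenyl pivalate | COc1cc(Br)cc(OC)c1OC(=O)C(C)(C)C | intermediate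
7 | 2,6-dimethoxy-4-(4,4,5,5-tetramethyl-1,3,2-dioxaborolan-2-yl)phenyl pivalate | COc1cc(B2OC(C)(C)C(C)(C)O2)cc(OC)c1OC(=O)C(C)(C)C | intermediate
8 | [3,5-dimethoxy-4-(pivaloyloxy)phenyl]boronic acid | COc1cc(B(O)O)cc(OC)c1OC(=O)C(C)(C)C | intermediate
9 | 4-[(2S)-6-bromo-8-methoxy-4-oxochroman-2-yl]-2,6-dimethoxyphenyl pivalate | COc1cc([C@@H]2CC(=O)c3cc(Br)cc(OC)c3O2)cc(OC)c1OC(=O)C(C)(C)C | intermediate
10 | 4-[(2S)-6-bromo-4,8-dimethoxy-2H-chromen-2-yl]-2,6-dimethoxyphenyl pivalate | COc1cc([C@@H]2C=C(OC)c3cc(Br)cc(OC)c3O2)cc(OC)c1OC(=O)C(C)(C)C | intermediate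
11 | 4-{(2R,3R)-3-[acetoxy(phenyl)-λ3-iodanyl]-6-bromo-4,4,8-trimethoxychroman-2-yl}-2,6-dimethoxyphenyl pivalate (2,3-trans; same spatial arrangement at C2 as in 9) | COc1cc([C@@H]2[C@@H](I(OC(C)=O)c4ccccc4)C(OC)(OC)c3cc(Br)cc(OC)c3O2)cc(OC)c1OC(=O)C(C)(C)C | intermediate
12 | methyl (2S,3S)-5-bromo-2-[3,5-dimethoxy-4-(pivaloyloxy)phenyl]-7-methoxy-2,3-dihydro-1-benzofuran-3-carboxylate (2,3-trans) | COc1cc([C@H]2Oc3c(OC)cc(Br)cc3[C@@H]2C(=O)OC)cc(OC)c1OC(=O)C(C)(C)C | intermediate
13 | 4-[(2S,3R)-5-bromo-3-(hydroxymethyl)-7-methoxy-2,3-dihydro-1-benzofuran-2-yl]-2,6-dimethoxyphenol | COc1cc([C@H]2Oc3c(OC)cc(Br)cc3[C@@H]2CO)cc(OC)c1O | intermediate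
14 | methyl acrylate | C=CC(=O)OC | starting material
15 | methyl (E)-3-[(2S,3R)-2-(4-hydroxy-3,5-dimethoxyphenyl)-3-(hydroxymethyl)-7-methoxy-2,3-dihydro-1-benzofuran-5-yl]prop-2-enoate | COc1cc([C@H]2Oc3c(OC)cc(/C=C/C(=O)OC)cc3[C@@H]2CO)cc(OC)c1O | intermediate
16 | (E)-3-[(2S,3R)-2-(4-hydroxy-3,5-dimethoxyphenyl)-3-(hydroxymethyl)-7-methoxy-2,3-dihydro-1-benzofuran-5-yl]prop-2-enoic acid | COc1cc([C@H]2Oc3c(OC)cc(/C=C/C(=O)O)cc3[C@@H]2CO)cc(OC)c1O | target

**Count**

Total steps: 10.
Longest linear sequence: 8 steps (5 to 16 through steps 3, 4, 5, 6, 7, 8, 9, 10); the branch from 1 has 7 steps.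

**Steps most likely to fail**

Step 7. The C3 iodane may collapse by elimination (dehydrogenation to the flavone) or by migration of the C2 aryl group instead of ring A. Acid-mediated opening of the flavanone to the chalcone before oxidation would also erode the enantiomeric purity.
Fallback: a Wolff ring contraction, which keeps the same aryl shift but allows only the carbonyl substituent (ring A) to migrate and uses no acid. It sets out from 9 and returns at 12. The kinetic enolate of 9 (LiN(SiMe3)2, THF, −78 °C) is acylated with CF3CO2CH2CF3 to give 3-trifluoroacetyl flavanone F1. Diazo transfer with MsN3 and Et3N in MeCN then gives 3-diazoflavanone F2. Irradiation of F2 in methanol should expel nitrogen with migration of ring A from the carbonyl carbon to C3, and methanol traps the ring-contracted ketene. The ester mixture, which is expected to contain cis ester F3, is equilibrated with DBU in toluene to the trans ester 12.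

Step 6. Facial discrimination may be insufficient, or transmetalation slow, with the electron-rich, doubly meta-substituted arylboronic acid, and protodeboronation may compete.
Fallback: resolution instead of asymmetric C–C bond formation, setting out from 4 and 8 and returning at 9. Conjugate addition with Pd(OCOCF3)2 and achiral 2,2'-bipyridine gives racemic flavanone F4. Kinetic resolution by asymmetric transfer hydrogenation with RuCl[(R,R)-TsDPEN](p-cymene) in HCO2H/Et3N is then expected to reduce the (R)-ketone to cis-flavan-4-ol F5 and leave (S)-flavanone 9, which is separated by chromatography. The catalyst antipode is chosen so that the (R)-ketone is the one consumed.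

Step 9. Oxidative addition into the electron-rich C5–Br bond may be slow, while at 100 °C in base the free syringyl phenol may be oxidised or bind palladium, so that the catalyst dies and the substrate degrades.
Fallback: a palladium-free chain extension on a protected substrate, setting out from 13 and returning at 15. Silylation (TBSCl, imidazole, DMF) gives bis-silyl ether F6. Bromine–lithium exchange (n-BuLi, THF, −78 °C) and quenching with DMF give aldehyde F7. Horner–Wadsworth–Emmons olefination with (MeO)2P(O)CH2CO2Me and NaH in THF gives the E bis-silyl cinnamate F8. Bu4NF buffered with AcOH in THF then removes both silyl groups to give 15.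

**Further compounds**

F1 | step 7 | 4-[(2S)-6-bromo-8-methoxy-4-oxo-3-(trifluoroacetyl)chroman-2-yl]-2,6-dimethoxyphenyl pivalate (C3 epimers and enol form) | COc1cc([C@@H]2C(C(=O)C(F)(F)F)C(=O)c3cc(Br)cc(OC)c3O2)cc(OC)c1OC(=O)C(C)(C)C
F2 | step 7 | 4-[(2R)-6-bromo-3-diazo-8-methoxy-4-oxochroman-2-yl]-2,6-dimethoxyphenyl pivalate (same spatial arrangement at C2 as in 9) | COc1cc([C@@H]2C(=[N+]=[N-])C(=O)c3cc(Br)cc(OC)c3O2)cc(OC)c1OC(=O)C(C)(C)C
F3 | step 7 | methyl (2S,3R)-5-bromo-2-[3,5-dimethoxy-4-(pivaloyloxy)phenyl]-7-methoxy-2,3-dihydro-1-benzofuran-3-carboxylate (2,3-cis) | COc1cc([C@H]2Oc3c(OC)cc(Br)cc3[C@H]2C(=O)OC)cc(OC)c1OC(=O)C(C)(C)C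
F4 | step 6 | racemic 4-(6-bromo-8-methoxy-4-oxochroman-2-yl)-2,6-dimethoxyphenyl pivalate | COc1cc(C2CC(=O)c3cc(Br)cc(OC)c3O2)cc(OC)c1OC(=O)C(C)(C)C
F5 | step 6 | 4-[(2R,4R)-6-bromo-4-hydroxy-8-methoxychroman-2-yl]-2,6-dimethoxyphenyl pivalate (2,4-cis) | COc1cc([C@H]2C[C@@H](O)c3cc(Br)cc(OC)c3O2)cc(OC)c1OC(=O)C(C)(C)C
F6 | step 9 | {4-[(2S,3R)-5-bromo-3-{[tert-butyl(dimethyl)silyl]oxymethyl}-7-methoxy-2,3-dihydro-1-benzofuran-2-yl]-2,6-dimethoxyphenoxy}(tert-butyl)dimethylsilane | COc1cc([C@H]2Oc3c(OC)cc(Br)cc3[C@@H]2CO[Si](C)(C)C(C)(C)C)cc(OC)c1O[Si](C)(C)C(C)(C)C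
F7 | step 9 | (2S,3R)-2-{4-[tert-butyl(dimethyl)silyl]oxy-3,5-dimethoxyphenyl}-3-{[tert-butyl(dimethyl)silyl]oxymethyl}-7-methoxy-2,3-dihydro-1-benzofuran-5-carbaldehyde | COc1cc([C@H]2Oc3c(OC)cc(C=O)cc3[C@@H]2CO[Si](C)(C)C(C)(C)C)cc(OC)c1O[Si](C)(C)C(C)(C)C
F8 | step 9 | methyl (E)-3-[(2S,3R)-2-{4-[tert-butyl(dimethyl)silyl]oxy-3,5-dimethoxyphenyl}-3-{[tert-butyl(dimethyl)silyl]oxymethyl}-7-methoxy-2,3-dihydro-1-benzofuran-5-yl]prop-2-enoate | COc1cc([C@H]2Oc3c(OC)cc(/C=C/C(=O)OC)cc3[C@@H]2CO[Si](C)(C)C(C)(C)C)cc(OC)c1O[Si](C)(C)C(C)(C)C
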